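**Retrosynthetic overview**

1. Numbering: C1 carries the isopropylidene carbon C15; C2, C3 are CH2CH2; C4 is the acetoxy carbon; C5 is CH2; C6=C7 is the enol ether; C8 is CHMe; C9 is CH2; C10 is the ring CH–O; C11 is CH2; C12–C13 is the oxirane; C14 is the ketone.
2. The route rests on the C12–C13 oxirane lying α,β to the C14 ketone inside the 14-membered carbocycle C1–C14. Cutting C12–C13 and O–C13 gives seco diketone 28 (C12 methyl ketone, C14 dichloromethyl ketone), to be closed by a samarium chloro-enolate aldol/Darzens cascade.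
3. 28 comes from the (Z)-C6=C7 enol ether made by Takai–Utimoto alkylidenation of lactone 12 (C7–C12 and the oxolane oxygen) with gem-dibromide 24 (C1–C6, C13–C15).
4. 12 comes from (S)-epichlorohydrin (C10), vinyl Grignard, malonate and trans-methylation (C8). 24 comes from (R)-linalool (C4) by a formaldehyde ene reaction at C1, LiCHCl2 addition at C14, and hydroboration/gem-dibromination at C6.
5. Ring order: oxolane first (step 2, as the lactone), then the 14-membered carbocycle and the oxirane together (step 17), then desilylation and acetylation.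

Key step: step 17

Remark: the carbinol carbons C12 (from step 5) and C14 (from step 10) are carried as mixtures of epimers, because both become carbonyl carbons in 28; their descriptors are left open in names and SMILES. The same holds for the transient centres in 7 and 15.

**Route**

Step 1
Reactants: 1 (S)-epichlorohydrin; 2 vinylmagnesium bromide
Product: 3 (2S)-1-chloropent-4-en-2-ol
Conditions: CuI (10 mol%), THF, −40 → −10 °C; aq. NH4Cl
Reagents that add atoms: none
Why: Copper-catalysed Grignard opening of the epoxide (SN2 at the unsubstituted ring carbon, faster than chloride displacement) leaves the C–O stereocentre, the future C10, untouched.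

Step 2
Reactants: 3 (2S)-1-chloropent-4-en-2-ol; 4 diethyl malonate
Product: 7 ethyl (5S)-2-oxo-5-(prop-2-enyl)oxolane-3-carboxylate (C3 epimers), via allyl oxirane 5 (not isolated), via hydroxy diester 6 (not isolated)
Conditions: NaOEt (2.1 equiv), EtOH, 0 °C → reflux; aq. HCl
Reagents that add atoms: none
Why: Malonic ester lactone synthesis: ethoxide closes the chlorohydrin to the epoxide, the sodium salt of diethyl malonate opens it at CH2 and the alkoxide lactonises, so the C10 configuration is carried over unchanged.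

Step 3
Reactants: 7 ethyl (5S)-2-oxo-5-(prop-2-enyl)oxolane-3-carboxylate
Product: 8 (5R)-5-(prop-2-enyl)oxolan-2-one
Conditions: LiCl, H2O, DMSO, 150 °C
Reagents that add atoms: none
Why: Krapcho dealkoxycarbonylation removes the activating ester under neutral salt conditions that leave the lactone and the C10 centre alone.

Step 4
Reactants: 8 (5R)-5-(prop-2-enyl)oxolan-2-one
Product: 10 (3S,5S)-3-methyl-5-(prop-2-enyl)oxolan-2-one, via lithium enolate 9 (not isolated)
Conditions: LiN(iPr)2 (LDA), THF, −78 °C; MeI, −78 → −45 °C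
Reagents that add atoms: lithium diisopropylamide, [Li]N(C(C)C)C(C)C (lithium stays only in 9); iodomethane, CI
Why: Kinetic enolate alkylation of a γ-substituted butyrolactone, in which iodomethane should approach the enolate face anti to the C10 substituent and so set C8 (S) trans to the side chain.

Step 5
Reactants: 10 (3S,5S)-3-methyl-5-(prop-2-enyl)oxolan-2-one
Product: 11 (3S,5R)-5-(2-hydroxypropyl)-3-methyloxolan-2-one (carbinol epimers)
Conditions: Co(acac)2 (20 mol%), PhSiH3, O2 (1 atm), THF, rt
Reagents that add atoms: dioxygen, O=O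
Why: Mukaiyama hydration (hydrogen-atom transfer from a cobalt hydride to the terminal alkene, O2 capture, reduction) gives the Markovnikov secondary alcohol at C12; no control is needed because C12 becomes a ketone.

Step 6
Reactants: 11 (3S,5R)-5-(2-hydroxypropyl)-3-methyloxolan-2-one
Product: 12 (3S,5R)-3-methyl-5-[2-(triethylsilyloxy)propyl]oxolan-2-one (carbinol epimers)
Conditions: TESCl, imidazole, DMAP (cat.), CH2Cl2, 0 °C → rt
Reagents that add atoms: chlorotriethylsilane, CC[Si](CC)(CC)Cl
Why: Standard silylation of a secondary alcohol masks C12–OH for the alkylidenation and gives an ether that fluoride removes before the hindered tertiary one.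

Step 7
Reactants: 13 (R)-linalool
Product: 14 (R)-linalool triethylsilyl ether
Conditions: TESOTf, 2,6-lutidine, CH2Cl2, −78 → 0 °C
Reagents that add atoms: triethylsilyl triflate, CC[Si](CC)(CC)OS(=O)(=O)C(F)(F)F
Why: Silylation of the hindered tertiary allylic alcohol by the silyl triflate and a hindered pyridine base does not ionise the C4–O bond, so the R configuration is kept.

Step 8
Reactants: 14 (R)-linalool triethylsilyl ether
Product: 15 (5R)-5-methyl-2-(prop-1-en-2-yl)-5-(triethylsilyloxy)hept-6-en-1-ol (C2 epimers)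
Conditions: (CH2O)n, Me2AlCl, CH2Cl2, −78 → 0 °C
Reagents that add atoms: formaldehyde (from paraformaldehyde), C=O
Why: Me2AlCl-promoted carbonyl-ene reaction of formaldehyde, which engages only the electron-rich trisubstituted alkene, bonds carbon to the less substituted C1 and takes hydrogen from a methyl group; the unselective C1 centre is erased in step 9.

Step 9
Reactants: 15 (5R)-5-methyl-2-(prop-1-en-2-yl)-5-(triethylsilyloxy)hept-6-en-1-ol
Product: 17 (5R)-5-methyl-2-(propan-2-ylidene)-5-(triethylsilyloxy)hept-6-enal, via β,γ-unsaturated aldehyde 16 (not isolated)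
Conditions: Dess–Martin periodinane, NaHCO3, CH2Cl2, 0 °C; then DBU (0.2 equiv), CH2Cl2, rt
Reagents that add atoms: none
Why: Dess–Martin oxidation gives the β,γ-unsaturated aldehyde without premature isomerisation, and catalytic DBU then moves the double bond into conjugation (prototropic isomerisation through the dienolate) to the tetrasubstituted enal.

Step 10
Reactants: 17 (5R)-5-methyl-2-(propan-2-ylidene)-5-(triethylsilyloxy)hept-6-enal
Product: 19 (6R)-1,1-dichloro-6-methyl-3-(propan-2-ylidene)-2,6-bis(triethylsilyloxy)oct-7-ene (C2 epimers), via lithium alkoxide 18 (not isolated)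
Conditions: CH2Cl2, n-BuLi, THF, −100 °C; 17, −100 → −78 °C; then TESOTf, −78 → −40 °C
Reagents that add atoms: dichloromethane, ClCCl; n-butyllithium, [Li]CCCC (lithium stays only in 18); triethylsilyl triflate, CC[Si](CC)(CC)OS(=O)(=O)C(F)(F)F
Why: 1,2-Addition of dichloromethyllithium (carbenoid from deprotonated CH2Cl2) to the enal, whose β-carbon is fully substituted, followed by O-silylation of the cold alkoxide before it can close to a chloro-epoxide; the C14 centre is left uncontrolled because it becomes the ketone.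

Step 11
Reactants: 19 (6R)-1,1-dichloro-6-methyl-3-(propan-2-ylidene)-2,6-bis(triethylsilyloxy)oct-7-ene
Product: 21 (3R)-8,8-dichloro-3-methyl-6-(propan-2-ylidene)-3,7-bis(triethylsilyloxy)octan-1-ol, via alkylborane 20 (not isolated)
Conditions: 9-BBN, THF, 0 → 40 °C; then aq. NaOH, H2O2, 0 °C
Reagents that add atoms: 9-borabicyclo[3.3.1]nonane, B1C2CCCC1CCC2 (boron stays only in 20); hydrogen peroxide, OO
Why: Anti-Markovnikov hydroboration–oxidation: 9-BBN adds only to the monosubstituted vinyl group (the tetrasubstituted alkene is inert) and alkaline peroxide replaces boron by hydroxyl at C6.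

Step 12
Reactants: 21 (3R)-8,8-dichloro-3-methyl-6-(propan-2-ylidene)-3,7-bis(triethylsilyloxy)octan-1-ol
Product: 22 (3R)-8,8-dichloro-3-methyl-6-(propan-2-ylidene)-3,7-bis(triethylsilyloxy)octanal
Conditions: Dess–Martin periodinane, NaHCO3, CH2Cl2, 0 °C → rt
Reagents that add atoms: none
Why: Dess–Martin oxidation under buffered neutral conditions gives the β-silyloxy aldehyde without β-elimination of the C4 silyloxy group.

Step 13
Reactants: 22 (3R)-8,8-dichloro-3-methyl-6-(propan-2-ylidene)-3,7-bis(triethylsilyloxy)octanal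
Product: 24 (6R)-8,8-dibromo-1,1-dichloro-6-methyl-3-(propan-2-ylidene)-2,6-bis(triethylsilyloxy)octane, via hydrazone 23 (not isolated)
Conditions: N2H4·H2O, EtOH, 4 Å MS, 0 °C → rt; then CuBr2, LiOtBu, THF, 0 °C → rt
Reagents that add atoms: hydrazine hydrate, NN.O (nitrogen stays only in 23); copper dibromide, Br[Cu]Br
Why: Hydrazone formation and copper dibromide oxidation (hydrazone to diazoalkane, then double bromide transfer with loss of N2) is the standard entry to gem-dibromides for ester alkylidenation and spares silyl ethers, the alkene and the CHCl2 group.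

Step 14
Reactants: 24 gem-dibromide; 12 (3S,5R)-3-methyl-5-[2-(triethylsilyloxy)propyl]oxolan-2-one (2 equiv, excess recovered)
Product: 26 (4R,6Z,8S,10R)-seco enol ether carrying OTES at C4 C12 C14 and CHCl2 at C13, via gem-dizinc species 25 (not isolated)
Conditions: Zn, PbCl2 (cat.), TiCl4, TMEDA, THF–CH2Cl2, 0 → 25 °C; then Et3N, aq. K2CO3
Reagents that add atoms: zinc, [Zn] (stays only in 25)
Why: Takai–Utimoto ester alkylidenation: zinc converts the gem-dibromide into the gem-dizinc species, which with low-valent titanium–TMEDA alkylidenates the lactone carbonyl under non-basic conditions (no epimerisation at C8, silyl ethers kept, and the CHCl2 group is a gem-dichloride as inert as the CH2Cl2 co-solvent), and the Z preference of the reagent is reinforced by allylic strain between C5 and the C8 methyl, placing C5 cis to the ring oxygen.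

Step 15
Reactants: 26 seco enol ether (three TES ethers)
Product: 27 (4R,6Z,8S,10R)-seco diol (C12–OH and C14–OH free; C4–OTES kept)
Conditions: Bu4NF–AcOH (1:1), THF, 0 °C → rt
Reagents that add atoms: none
Why: Buffered fluoride desilylation should cleave the two secondary TES ethers (C12 unhindered, C14 activated by its electron-poor alkoxide) well before the hindered tertiary C4 ether, while the acetate buffer protects the acid-labile enol ether and the base-labile dichloromethyl carbinol.

Step 16
Reactants: 27 seco diol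
Product: 28 (4R,6Z,8S,10R)-seco diketone (C12 methyl ketone and C14 dichloromethyl ketone; C4–OTES)
Conditions: Dess–Martin periodinane, pyridine, CH2Cl2, 0 °C → rt
Reagents that add atoms: none
Why: Dess–Martin oxidation of both secondary alcohols; pyridine buffering protects the exocyclic enol ether, and the neutral medium avoids enolisation at C11 and loss of the C10 oxygen by β-elimination.

Step 17
Reactants: 28 seco diketone
Product: 31 (4R,6Z,8S,10R,12S,13R)-macrocyclic epoxy ketone with C4–OTES, via samarium chloro-enolate 29 (not isolated), via samarium chloro-aldolate 30 (not isolated)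
Conditions: SmI2 (2.0 equiv, 0.1 M in THF) and 28 added simultaneously over 3 h to THF (final 2 mM), −78 °C; then → 0 °C; K2CO3, MeOH, 0 °C in the same flask if chlorohydrin remains
Reagents that add atoms: samarium diiodide, I[Sm]I (samarium stays only in 29 and 30)
Why: Proposed new method: two electrons from SmI2 cleave one C13–Cl bond of the α,α-dichloro ketone, the most reducible group present, and give the trivalent-samarium chloro-enolate 29, which is carbon-nucleophilic only at C13 because C1 has no hydrogen; it adds to the C12 ketone in an aldol (Reformatsky-type) closure of the 14-membered carbocycle, and the samarium alkoxide 30 then displaces the second chloride at C13 in a 3-exo-tet SN2 (Darzens) closure of the oxirane. The closest known reactions are the SmI2-mediated intramolecular Reformatsky macrocyclisation of α-halo carbonyl compounds onto aldehydes, the intermolecular SmI2 halo-aldol of α,α-dihalo carbonyl compounds, and the Darzens halohydrin-to-epoxide closure; new are their fusion in one flask and a ketone acceptor in the macrocyclisation. C12 should be set by a six-membered chelate of trivalent samarium between the C12 carbonyl oxygen and the C10 ring oxygen, which exposes the face that puts the new C12–O bond anti to O10 (12S); C13 follows from chloride leaving anti to the attacking oxygen, and since the chloro-aldolates can interconvert by retro-aldol and C13 enolisation they should funnel into the less strained trans oxirane (C11 anti to C14, 13R). The step needs a single chemoselective C–Cl reduction, a non-basic enolate (a base would enolise C11 and expel the enol ether oxygen from C10), and no reductant left when the epoxy ketone appears, because SmI2 opens α,β-epoxy ketones; metering exactly two equivalents of SmI2 together with the substrate into cold THF at high dilution is meant to secure all three. Neither the facial bias nor the trans closure has direct precedent, so the risk of the route sits here.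

Step 18
Reactants: 31 macrocyclic epoxy ketone TES ether
Product: 32 (4R,6Z,8S,10R,12S,13R)-macrocyclic epoxy ketone with free C4–OH
Conditions: Bu4NF, THF, 0 °C → rt; neutral work-up
Reagents that add atoms: none
Why: Fluoride desilylation of the tertiary TES ether; acid is excluded throughout because the free C4 hydroxyl could add to the C6=C7 enol ether to form a spiroketal.

Step 19
Reactants: 32 macrocyclic tertiary alcohol
Product: 33 CNP0162736.1 (target)
Conditions: Ac2O, DMAP, Et3N, CH2Cl2, rt
Reagents that add atoms: acetic anhydride, CC(=O)OC(C)=O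
Why: DMAP-catalysed acylation of the tertiary alcohol under basic acid-free conditions; no stereocentre is touched.

**Compound list**

1 | (S)-epichlorohydrin | ClC[C@@H]1CO1 | starting material
2 | vinylmagnesium bromide | C=C[Mg]Br | starting material
3 | (2S)-1-chloropent-4-en-2-ol | ClC[C@@H](O)CC=C | intermediate
4 | diethyl malonate | CCOC(=O)CC(=O)OCC | starting material
5 | (2S)-2-(prop-2-enyl)oxirane | C=CC[C@H]1CO1 | intermediate (not isolated)
6 | diethyl 2-[(2S)-2-hydroxypent-4-enyl]propanedioate | CCOC(=O)C(C[C@@H](O)CC=C)C(=O)OCC | intermediate (not isolated)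
7 | ethyl (5S)-2-oxo-5-(prop-2-enyl)oxolane-3-carboxylate, C3 epimers | CCOC(=O)C1C[C@H](CC=C)OC1=O | intermediate
8 | (5R)-5-(prop-2-enyl)oxolan-2-one | C=CC[C@H]1CCC(=O)O1 | intermediate
9 | lithium enolate of 8 | C=CC[C@H]1CC=C(O[Li])O1 | intermediate (not isolated)
10 | (3S,5S)-3-methyl-5-(prop-2-enyl)oxolan-2-one (trans) | C=CC[C@H]1C[C@H](C)C(=O)O1 | intermediate
11 | (3S,5R)-5-(2-hydroxypropyl)-3-methyloxolan-2-one, carbinol epimers | CC(O)C[C@H]1C[C@H](C)C(=O)O1 | intermediate
12 | (3S,5R)-3-methyl-5-[2-(triethylsilyloxy)propyl]oxolan-2-one, carbinol epimers | CC[Si](CC)(CC)OC(C)C[C@H]1C[C@H](C)C(=O)O1 | intermediate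
13 | (R)-linalool | CC(C)=CCC[C@@](C)(O)C=C | starting material
14 | (3R)-3,7-dimethyl-3-(triethylsilyloxy)octa-1,6-diene | CC(C)=CCC[C@@](C)(O[Si](CC)(CC)CC)C=C | intermediate
15 | (5R)-5-methyl-2-(prop-1-en-2-yl)-5-(triethylsilyloxy)hept-6-en-1-ol, C2 epimers | C=C(C)C(CO)CC[C@@](C)(O[Si](CC)(CC)CC)C=C | intermediate
16 | (5R)-5-methyl-2-(prop-1-en-2-yl)-5-(triethylsilyloxy)hept-6-enal | C=C(C)C(C=O)CC[C@@](C)(O[Si](CC)(CC)CC)C=C | intermediate (not isolated)
17 | (5R)-5-methyl-2-(propan-2-ylidene)-5-(triethylsilyloxy)hept-6-enal | CC(C)=C(C=O)CC[C@@](C)(O[Si](CC)(CC)CC)C=C | intermediate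
18 | lithium (6R)-1,1-dichloro-6-methyl-3-(propan-2-ylidene)-6-(triethylsilyloxy)oct-7-en-2-olate | CC(C)=C(C(O[Li])C(Cl)Cl)CC[C@@](C)(O[Si](CC)(CC)CC)C=C | intermediate (not isolated)
19 | (6R)-1,1-dichloro-6-methyl-3-(propan-2-ylidene)-2,6-bis(triethylsilyloxy)oct-7-ene, C2 epimers | CC(C)=C(C(O[Si](CC)(CC)CC)C(Cl)Cl)CC[C@@](C)(O[Si](CC)(CC)CC)C=C | intermediate
20 | B-alkyl-9-borabicyclo[3.3.1]nonane from 19 (boron on C6 of the target numbering) | CC(C)=C(C(O[Si](CC)(CC)CC)C(Cl)Cl)CC[C@@](C)(O[Si](CC)(CC)CC)CCB1C2CCCC1CCC2 | intermediate (not isolated)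
21 | (3R)-8,8-dichloro-3-methyl-6-(propan-2-ylidene)-3,7-bis(triethylsilyloxy)octan-1-ol | CC(C)=C(C(O[Si](CC)(CC)CC)C(Cl)Cl)CC[C@@](C)(O[Si](CC)(CC)CC)CCO | intermediate
22 | (3R)-8,8-dichloro-3-methyl-6-(propan-2-ylidene)-3,7-bis(triethylsilyloxy)octanal | CC(C)=C(C(O[Si](CC)(CC)CC)C(Cl)Cl)CC[C@@](C)(O[Si](CC)(CC)CC)CC=O | intermediate
23 | hydrazone of 22 | CC(C)=C(C(O[Si](CC)(CC)CC)C(Cl)Cl)CC[C@@](C)(O[Si](CC)(CC)CC)CC=NN | intermediate (not isolated)
24 | (6R)-8,8-dibromo-1,1-dichloro-6-methyl-3-(propan-2-ylidene)-2,6-bis(triethylsilyloxy)octane | CC(C)=C(C(O[Si](CC)(CC)CC)C(Cl)Cl)CC[C@@](C)(O[Si](CC)(CC)CC)CC(Br)Br | intermediate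
25 | gem-bis(bromozincio) species from 24 | CC(C)=C(C(O[Si](CC)(CC)CC)C(Cl)Cl)CC[C@@](C)(O[Si](CC)(CC)CC)CC([Zn]Br)[Zn]Br | intermediate (not isolated)
26 | (4R,6Z,8S,10R)-seco enol ether: 2-alkylidene oxolane (O, C7–C10) linking C1–C6 to C11–C12; OTES at C4, C12 and C14; CHCl2 at C13 | CC[Si](CC)(CC)O[C@@](C)(C/C=C1\O[C@H](C[C@@H]1C)CC(C)O[Si](CC)(CC)CC)CCC(C(O[Si](CC)(CC)CC)C(Cl)Cl)=C(C)C | intermediate
27 | (4R,6Z,8S,10R)-seco diol: as 26 with free C12–OH and C14–OH | CC[Si](CC)(CC)O[C@@](C)(C/C=C1\O[C@H](C[C@@H]1C)CC(C)O)CCC(C(O)C(Cl)Cl)=C(C)C | intermediate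
28 | (4R,6Z,8S,10R)-seco diketone: C12 methyl ketone, C14 dichloromethyl ketone, C4–OTES | CC[Si](CC)(CC)O[C@@](C)(C/C=C1\O[C@H](C[C@@H]1C)CC(C)=O)CCC(C(=O)C(Cl)Cl)=C(C)C | intermediate
29 | trivalent-samarium chloro-enolate of 28 (O–SmI2 on C14, C13=CHCl) | CC[Si](CC)(CC)O[C@@](C)(C/C=C1\O[C@H](C[C@@H]1C)CC(C)=O)CCC(C(O[Sm](I)I)=CCl)=C(C)C | intermediate (not isolated)
30 | (12S,13S)-macrocyclic chloro-aldolate (C12–O–SmI2, C13–Cl) | CC[Si](CC)(CC)O[C@@]1(C)C/C=C2\O[C@H](C[C@@H]2C)C[C@](C)(O[Sm](I)I)[C@H](Cl)C(=O)C(=C(C)C)CC1 | intermediate (not isolated)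
31 | (4R,6Z,8S,10R,12S,13R)-O-triethylsilyl analogue of the target | CC[Si](CC)(CC)O[C@@]1(C)C/C=C2\O[C@H](C[C@@H]2C)C[C@]2(C)O[C@H]2C(=O)C(=C(C)C)CC1 | intermediate
32 | (4R,6Z,8S,10R,12S,13R)-deacetyl target (free C4–OH) | O[C@@]1(C)C/C=C2\O[C@H](C[C@@H]2C)C[C@]2(C)O[C@H]2C(=O)C(=C(C)C)CC1 | intermediate
33 | CNP0162736.1 | CC(=O)O[C@@]1(C)C/C=C2\O[C@H](C[C@@H]2C)C[C@]2(C)O[C@H]2C(=O)C(=C(C)C)CC1 | target

**Step count**

Total: 19 steps. Longest linear sequence: 13 steps (steps 7–19, from (R)-linalool); the lactone branch is 6 steps before the coupling.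

**Steps most likely to fail**

1. Step 17 (key step).
   - What may go wrong: protonation or intermolecular reaction of the samarium enolate instead of closure of the 14-membered ring; addition to the wrong C12 face or closure to the cis oxirane; reductive opening of the epoxy ketone by residual SmI2.
   - Fallback (ring-closing metathesis at C12=C13, then epoxidation; sets out from 11 and 17, comes back at 31): 11 is oxidised with Dess–Martin periodinane to methyl ketone lactone F1 and methylenated without base (Zn, CH2Br2, TiCl4) to methallyl lactone F2. Enal 17 is reduced with iBu2AlH to allylic alcohol F3 and silylated (TESCl, imidazole) to bis-silyl ether F4. F4 is taken through the conditions of steps 11–13: alkylborane F5, primary alcohol F6, aldehyde F7, hydrazone F8, gem-dibromide F9. Takai–Utimoto coupling of F9 (through gem-dizinc species F10) with F2 should give enol ether F11. Buffered Bu4NF–AcOH frees the primary allylic alcohol F12 with the tertiary ether kept; MnO2 gives enal F13; vinylmagnesium bromide gives dienyl carbinol F14; Dess–Martin periodinane gives vinyl ketone F15. Second-generation Hoveyda–Grubbs catalyst at high dilution should close the ring to the (E)-C12=C13 macrocyclic dienone F16 with loss of ethene. Weitz–Scheffer epoxidation (t-BuOOH, DBU) should attack only the less hindered trisubstituted enone and give the trans oxirane 31; the face would be under substrate control and the C12/C13 epimers would have to be separated.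

2. Step 14 (Takai–Utimoto coupling).
   - What may go wrong: the titanium alkylidene decays (β-hydride loss, dimerisation) faster than it adds to the α-branched lactone, so that a near-equimolar coupling of two advanced fragments stalls, or the enol ether geometry erodes.
   - Fallback (modified Julia olefination of the lactone; sets out from 21, comes back at 26): Mitsunobu reaction of 21 with 2-mercaptobenzothiazole (PPh3, DIAD) gives benzothiazolyl sulfide F17. Oxidation with buffered H2O2 and (NH4)6Mo7O24 gives benzothiazolyl sulfone F18. Its anion (LiN(SiMe3)2, THF, −78 °C) adds to lactone 12 to give hemiketal adduct F19, and DBU then triggers the Smiles rearrangement and loss of SO2 to give enol ether 26. The Z isomer would be favoured by the C5/C8-methyl allylic strain and separated if necessary.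

3. Step 8 (ene reaction).
   - What may go wrong: ionisation of the tertiary allylic silyl ether by the aluminium Lewis acid, or capture of the developing C15 cation by the C4 oxygen (tetrahydropyran formation), instead of the ene hydrogen transfer.
   - Fallback ([2,3]-Wittig–Still rearrangement; sets out from 14, comes back at 15): allylic oxidation of 14 with SeO2 (cat.) and t-BuOOH, followed by NaBH4, gives (E)-allylic alcohol F20. KH and Bu3SnCH2I give stannylmethyl ether F21. Tin–lithium exchange with n-BuLi at −78 °C starts the [2,3]-sigmatropic shift that bonds the CH2OH carbon to C1 and moves the double bond into the isopropenyl position, giving 15.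

**Further compounds**

F1 | step 17 | (3S,5R)-3-methyl-5-(2-oxopropyl)oxolan-2-one | CC(=O)C[C@H]1C[C@H](C)C(=O)O1
F2 | step 17 | (3S,5R)-3-methyl-5-(2-methylprop-2-enyl)oxolan-2-one | C=C(C)C[C@H]1C[C@H](C)C(=O)O1
F3 | step 17 | (5R)-5-methyl-2-(propan-2-ylidene)-5-(triethylsilyloxy)hept-6-en-1-ol | CC(C)=C(CO)CC[C@@](C)(O[Si](CC)(CC)CC)C=C
F4 | step 17 | (3R)-3-methyl-6-(propan-2-ylidene)-3,7-bis(triethylsilyloxy)hept-1-ene | CC(C)=C(CO[Si](CC)(CC)CC)CC[C@@](C)(O[Si](CC)(CC)CC)C=C
F5 | step 17 | B-alkyl-9-borabicyclo[3.3.1]nonane from F4 | CC(C)=C(CO[Si](CC)(CC)CC)CC[C@@](C)(O[Si](CC)(CC)CC)CCB1C2CCCC1CCC2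
F6 | step 17 | (3R)-3-methyl-6-(propan-2-ylidene)-3,7-bis(triethylsilyloxy)heptan-1-ol | CC(C)=C(CO[Si](CC)(CC)CC)CC[C@@](C)(O[Si](CC)(CC)CC)CCO
F7 | step 17 | (3R)-3-methyl-6-(propan-2-ylidene)-3,7-bis(triethylsilyloxy)heptanal | CC(C)=C(CO[Si](CC)(CC)CC)CC[C@@](C)(O[Si](CC)(CC)CC)CC=O
F8 | step 17 | hydrazone of F7 | CC(C)=C(CO[Si](CC)(CC)CC)CC[C@@](C)(O[Si](CC)(CC)CC)CC=NN
F9 | step 17 | (5R)-7,7-dibromo-5-methyl-2-(propan-2-ylidene)-1,5-bis(triethylsilyloxy)heptane | CC(C)=C(CO[Si](CC)(CC)CC)CC[C@@](C)(O[Si](CC)(CC)CC)CC(Br)Br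
F10 | step 17 | gem-bis(bromozincio) species from F9 | CC(C)=C(CO[Si](CC)(CC)CC)CC[C@@](C)(O[Si](CC)(CC)CC)CC([Zn]Br)[Zn]Br
F11 | step 17 | (4R,6Z,8S,10R)-enol ether with C12 isopropenyl terminus, C14 CH2OTES and C4–OTES | CC[Si](CC)(CC)O[C@@](C)(C/C=C1\O[C@H](C[C@@H]1C)CC(C)=C)CCC(CO[Si](CC)(CC)CC)=C(C)C
F12 | step 17 | primary allylic alcohol from F11 | CC[Si](CC)(CC)O[C@@](C)(C/C=C1\O[C@H](C[C@@H]1C)CC(C)=C)CCC(CO)=C(C)C
F13 | step 17 | enal from F12 | CC[Si](CC)(CC)O[C@@](C)(C/C=C1\O[C@H](C[C@@H]1C)CC(C)=C)CCC(C=O)=C(C)C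
F14 | step 17 | dienyl carbinol (C14 epimers) | CC[Si](CC)(CC)O[C@@](C)(C/C=C1\O[C@H](C[C@@H]1C)CC(C)=C)CCC(C(O)C=C)=C(C)C
F15 | step 17 | vinyl ketone (C14 ketone, C13=CH2) | CC[Si](CC)(CC)O[C@@](C)(C/C=C1\O[C@H](C[C@@H]1C)CC(C)=C)CCC(C(=O)C=C)=C(C)C
F16 | step 17 | (4R,6Z,8S,10R,12E)-macrocyclic dienone | CC[Si](CC)(CC)O[C@@]1(C)C/C=C2\O[C@H](C[C@@H]2C)C/C(C)=C/C(=O)C(=C(C)C)CC1
F17 | step 14 | 2-benzothiazolyl sulfide of 21 | CC(C)=C(C(O[Si](CC)(CC)CC)C(Cl)Cl)CC[C@@](C)(O[Si](CC)(CC)CC)CCSc1nc2ccccc2s1
F18 | step 14 | 2-benzothiazolyl sulfone | CC(C)=C(C(O[Si](CC)(CC)CC)C(Cl)Cl)CC[C@@](C)(O[Si](CC)(CC)CC)CCS(=O)(=O)c1nc2ccccc2s1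
F19 | step 14 | hemiketal adduct of the sulfone anion and lactone 12 (C6 and C7 epimers) | CC[Si](CC)(CC)O[C@@](C)(CC(S(=O)(=O)c1nc2ccccc2s1)C1(O)O[C@H](C[C@@H]1C)CC(C)O[Si](CC)(CC)CC)CCC(C(O[Si](CC)(CC)CC)C(Cl)Cl)=C(C)C
F20 | step 8 | (2E,6R)-2,6-dimethyl-6-(triethylsilyloxy)octa-2,7-dien-1-ol | OC/C(C)=C/CC[C@@](C)(O[Si](CC)(CC)CC)C=C
F21 | step 8 | (tributylstannyl)methyl ether of F20 | CCCC[Sn](CCCC)(CCCC)COC/C(C)=C/CC[C@@](C)(O[Si](CC)(CC)CC)C=C
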